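**Retrosynthetic overview** (cyclohepta[b]furan numbering for the tropone part)
1. The tropone is built last on a spiro γ-lactone by a [5+2] double condensation with 1,1-dimethoxyacetone: C3a=C4 by acid-mediated vinylogous aldol closure/aromatisation, C5=C6 by Knoevenagel condensation.
2. C8–C8a comes from Claisen addition of the methyl 3-oxopentanoate dianion to the lactone carbonyl; the lactone oxygen becomes the dihydrofuran oxygen.
3. Key disconnection: the spiro C2–C3 bond, made by SmI2 ketyl-radical addition of a cis-2,6-dimethylcyclohexanone to methyl acrylate, which sets the spiro centre.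
4. The ketone comes from 2-methylcyclohex-2-enone: asymmetric conjugate addition/Michael trapping (CH and quaternary centres), Mukaiyama hydration (tertiary alcohol), α-methylenation/hydrogenation (ring methyl).
5. Ring order: cyclohexane (bought) → spiro lactone (future dihydrofuran) → tropone.

Assumption: the target is taken exactly as the SMILES draws it, i.e. (1'R,2'R,3'S,6'R); iodomethane, formaldehyde, O2 and LiOH are treated as atom-adding reagents and carry no compound number.

Step 1
Reactants: 1 2-methylcyclohex-2-en-1-one; 2 prop-1-en-2-ylmagnesium bromide; 3 methyl acrylate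
Product: 5 methyl 3-[(1R,6R)-1-methyl-2-oxo-6-(prop-1-en-2-yl)cyclohexyl]propanoate, via bromomagnesium enolate 4 (not isolated)
Conditions: CuBr·SMe2 (5 mol%), (R)-1-[(S)-2-(diphenylphosphino)ferrocenyl]ethyldicyclohexylphosphine (6 mol%; the antipode if the sense of induction requires it), 2 (1.2 equiv), t-BuOMe, −78 °C; then 3 (1.3 equiv), THF, −78 → −30 °C; aq. NH4Cl
Reagents that add atoms: none
Why: Copper-catalysed asymmetric conjugate addition sets the ring CH centre under ligand control, and the tetrasubstituted magnesium enolate is then trapped by Michael addition on the face anti to the new isopropenyl group, so the quaternary centre forms with the propanoate chain trans to it (tandem conjugate addition–Michael reaction).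

Step 2
Reactants: 5 methyl 3-[(1R,6R)-1-methyl-2-oxo-6-(prop-1-en-2-yl)cyclohexyl]propanoate
Product: 6 methyl 3-[(1R,6S)-6-(2-hydroxypropan-2-yl)-1-methyl-2-oxocyclohexyl]propanoate
Conditions: Co(acac)2 (10 mol%), PhSiH3 (2.5 equiv), O2 (1 atm), i-PrOH, 0 °C → rt
Reagents that add atoms: dioxygen, O=O
Why: Mukaiyama hydration, in which hydrogen-atom transfer to the 1,1-disubstituted alkene gives the tertiary radical that is trapped by O2 and reduced to the Markovnikov alcohol; no stereocentre is made or touched (the descriptor changes from R to S only through substituent priority).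

Step 3
Reactants: 6 methyl 3-[(1R,6S)-6-(2-hydroxypropan-2-yl)-1-methyl-2-oxocyclohexyl]propanoate
Product: 7 methyl 3-[(1R,6S)-6-(2-hydroxypropan-2-yl)-1-methyl-3-methylidene-2-oxocyclohexyl]propanoate
Conditions: (CH2O)n (3 equiv), N-methylanilinium trifluoroacetate (1.5 equiv), THF, reflux
Reagents that add atoms: formaldehyde (used as paraformaldehyde), C=O
Why: Mannich-type α-methylenation (Gras conditions) can only take place at the single enolisable α-CH2 because the other α-carbon is quaternary; no stereocentre is formed.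

Step 4
Reactants: 7 methyl 3-[(1R,6S)-6-(2-hydroxypropan-2-yl)-1-methyl-3-methylidene-2-oxocyclohexyl]propanoate
Product: 8 methyl 3-[(1R,3R,6S)-6-(2-hydroxypropan-2-yl)-1,3-dimethyl-2-oxocyclohexyl]propanoate
Conditions: H2 (1 atm), 5% Pd/C, EtOAc, 0 °C, 30 min; filtered and used crude
Reagents that add atoms: none
Why: Heterogeneous hydrogenation of the exocyclic enone delivers hydrogen from the ring face opposite the axial methyl of the quaternary carbon (1,3 to the methylene), giving the kinetic cis-2,6-dimethyl ketone (new centre 3R), which sees neither base nor acid before step 5.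

Step 5
Reactants: 8 methyl 3-[(1R,3R,6S)-6-(2-hydroxypropan-2-yl)-1,3-dimethyl-2-oxocyclohexyl]propanoate; 3 methyl acrylate
Product: 11 3-[(5R,6R,7S,10R)-7-(2-hydroxypropan-2-yl)-6,10-dimethyl-2-oxo-1-oxaspiro[4.5]decan-6-yl]propanoic acid, via spirolactone methyl ester 9 (not isolated), via hydroxy diacid 10 (not isolated)
Conditions: SmI2 (2.5 equiv), 3 (3 equiv), t-BuOH (2 equiv), THF, 0 °C; then LiOH (5 equiv), THF/H2O, rt; then 1 M HCl to pH 2, rt
Reagents that add atoms: lithium hydroxide, [Li+].[OH-]
Why: SmI2 ketyl–olefin coupling (key radical step), in which the samarium ketyl radical adds to the acrylate β-carbon from the face anti to the two α-methyl groups and the hydroxypropyl group, while the bulky O–Sm stays on their face, so the spiro centre is set as 5R before the alkoxide lactonises; saponification then frees the side-chain acid and acidification re-closes the γ-lactone (five-membered ring favoured over the δ-lactone with the other chain).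

Step 6
Reactants: 11 3-[(5R,6R,7S,10R)-7-(2-hydroxypropan-2-yl)-6,10-dimethyl-2-oxo-1-oxaspiro[4.5]decan-6-yl]propanoic acid; 12 methyl 3-oxobutanoate
Product: 15 3-[(2E,5R,6R,7S,10R)-7-(2-hydroxypropan-2-yl)-2-(5-methoxy-3,5-dioxopentan-2-ylidene)-6,10-dimethyl-1-oxaspiro[4.5]decan-6-yl]propanoic acid, via methyl 3-oxopentanoate dianion 13 (not isolated), via hydroxy diketo ester 14 (not isolated)
Conditions: 12 (3 equiv), LiN(i-Pr)2 (6.2 equiv), THF, 0 °C; MeI (3 equiv), 0 °C; LiN(i-Pr)2 (3.1 equiv), −78 °C; then 11 pre-treated with LiN(i-Pr)2 (2 equiv), −78 → 0 °C; AcOH; then pyridinium p-toluenesulfonate (10 mol%), CH2Cl2, rt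
Reagents that add atoms: iodomethane, CI
Why: γ-Methylation of the acetoacetate dianion, Claisen-type acylation of the new dianion at its γ-carbon by the lactone carbonyl (carboxylate and alkoxide are inert) and acid-catalysed cyclodehydration of the tertiary hydroxy diketone give the (E)-alkylidene tetrahydrofuran (a vinylogous ester) without breaking the spiro C–O bond, so no stereocentre changes.

Step 7
Reactants: 15 3-[(2E,5R,6R,7S,10R)-7-(2-hydroxypropan-2-yl)-2-(5-methoxy-3,5-dioxopentan-2-ylidene)-6,10-dimethyl-1-oxaspiro[4.5]decan-6-yl]propanoic acid; 16 1,1-dimethoxypropan-2-one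
Product: 17 3-[(2E,5R,6R,7S,10R)-2-[(4E)-6,6-dimethoxy-4-(methoxycarbonyl)-5-methyl-3-oxohex-4-en-2-ylidene]-7-(2-hydroxypropan-2-yl)-6,10-dimethyl-1-oxaspiro[4.5]decan-6-yl]propanoic acid
Conditions: TiCl4 (2.2 equiv), pyridine (8 equiv), 16 (2 equiv), THF, 0 °C → rt; aqueous work-up
Reagents that add atoms: none
Why: Knoevenagel condensation (Lehnert conditions) joins the only doubly activated methylene, between the ketone and the methyl ester, to the activated ketone of the α-keto acetal; the alkylidene geometry is not controlled but equilibrates in step 8, and no stereocentre is formed.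

Step 8
Reactants: 17 3-[(2E,5R,6R,7S,10R)-2-[(4E)-6,6-dimethoxy-4-(methoxycarbonyl)-5-methyl-3-oxohex-4-en-2-ylidene]-7-(2-hydroxypropan-2-yl)-6,10-dimethyl-1-oxaspiro[4.5]decan-6-yl]propanoic acid
Product: 18 3-[(1'R,2'R,3'S,6'R)-3'-(2-hydroxypropan-2-yl)-6-(methoxycarbonyl)-2',5,6',8-tetramethyl-7-oxo-3,7-dihydrospiro[cyclohepta[b]furan-2,1'-cyclohexan]-2'-yl]propanoic acid (CNP0448476.2)
Conditions: pyridinium p-toluenesulfonate (30 mol%), toluene, 4 Å molecular sieves, 70 °C
Reagents that add atoms: none
Why: Proposed new method: mild acid ionises the allylic dimethyl acetal to a conjugated oxocarbenium ion and equilibrates the exocyclic enol ether with its endocyclic 4,5-dihydrofuran tautomer, whose nucleophilic β-carbon closes the seven-membered ring, and loss of the second methanol gives the aromatic 3-alkoxytropone, the closest known reaction type being the acid-catalysed intramolecular vinylogous (Mukaiyama/Prins-type) aldol condensation of enol ethers with acetals; the weak pyridinium acid does not ionise the tertiary spiro C–O bond, so all four stereocentres are kept.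

**Compound list**
1 | 2-methylcyclohex-2-en-1-one | CC1=CCCCC1=O | starting material
2 | prop-1-en-2-ylmagnesium bromide (isopropenylmagnesium bromide) | CC(=C)[Mg]Br | starting material
3 | methyl acrylate (methyl prop-2-enoate) | C=CC(=O)OC | starting material
4 | bromomagnesium (3R)-2-methyl-3-(prop-1-en-2-yl)cyclohex-1-en-1-olate | CC1=C(O[Mg]Br)CCC[C@@H]1C(C)=C | intermediate
5 | methyl 3-[(1R,6R)-1-methyl-2-oxo-6-(prop-1-en-2-yl)cyclohexyl]propanoate | O=C1CCC[C@H](C(C)=C)[C@@]1(C)CCC(=O)OC | intermediate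
6 | methyl 3-[(1R,6S)-6-(2-hydroxypropan-2-yl)-1-methyl-2-oxocyclohexyl]propanoate | O=C1CCC[C@H](C(C)(C)O)[C@@]1(C)CCC(=O)OC | intermediate
7 | methyl 3-[(1R,6S)-6-(2-hydroxypropan-2-yl)-1-methyl-3-methylidene-2-oxocyclohexyl]propanoate | O=C1C(=C)CC[C@H](C(C)(C)O)[C@@]1(C)CCC(=O)OC | intermediate
8 | methyl 3-[(1R,3R,6S)-6-(2-hydroxypropan-2-yl)-1,3-dimethyl-2-oxocyclohexyl]propanoate | O=C1[C@H](C)CC[C@H](C(C)(C)O)[C@@]1(C)CCC(=O)OC | intermediate
9 | methyl 3-[(5R,6R,7S,10R)-7-(2-hydroxypropan-2-yl)-6,10-dimethyl-2-oxo-1-oxaspiro[4.5]decan-6-yl]propanoate | O=C1CC[C@@]2(O1)[C@H](C)CC[C@H](C(C)(C)O)[C@@]2(C)CCC(=O)OC | intermediate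
10 | 3-[(1R,2R,3S,6R)-2-(2-carboxyethyl)-1-hydroxy-3-(2-hydroxypropan-2-yl)-2,6-dimethylcyclohexyl]propanoic acid | O[C@]1(CCC(=O)O)[C@H](C)CC[C@H](C(C)(C)O)[C@@]1(C)CCC(=O)O | intermediate
11 | 3-[(5R,6R,7S,10R)-7-(2-hydroxypropan-2-yl)-6,10-dimethyl-2-oxo-1-oxaspiro[4.5]decan-6-yl]propanoic acid | O=C1CC[C@@]2(O1)[C@H](C)CC[C@H](C(C)(C)O)[C@@]2(C)CCC(=O)O | intermediate
12 | methyl 3-oxobutanoate (methyl acetoacetate) | CC(=O)CC(=O)OC | starting material
13 | methyl 3-oxopentanoate (made and used in the flask as its dilithium dianion) | CCC(=O)CC(=O)OC | intermediate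
14 | 3-[(1R,2R,3S,6R)-1-hydroxy-3-(2-hydroxypropan-2-yl)-1-(7-methoxy-4-methyl-3,5,7-trioxoheptyl)-2,6-dimethylcyclohexyl]propanoic acid (chain C4 epimeric, enolised) | O[C@]1(CCC(=O)C(C)C(=O)CC(=O)OC)[C@H](C)CC[C@H](C(C)(C)O)[C@@]1(C)CCC(=O)O | intermediate
15 | 3-[(2E,5R,6R,7S,10R)-7-(2-hydroxypropan-2-yl)-2-(5-methoxy-3,5-dioxopentan-2-ylidene)-6,10-dimethyl-1-oxaspiro[4.5]decan-6-yl]propanoic acid | COC(=O)CC(=O)/C(C)=C1\CC[C@@]2(O1)[C@H](C)CC[C@H](C(C)(C)O)[C@@]2(C)CCC(=O)O | intermediate
16 | 1,1-dimethoxypropan-2-one | CC(=O)C(OC)OC | starting material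
17 | 3-[(2E,5R,6R,7S,10R)-2-[(4E)-6,6-dimethoxy-4-(methoxycarbonyl)-5-methyl-3-oxohex-4-en-2-ylidene]-7-(2-hydroxypropan-2-yl)-6,10-dimethyl-1-oxaspiro[4.5]decan-6-yl]propanoic acid (reactive alkylidene isomer shown) | COC(=O)/C(=C(\C)C(OC)OC)C(=O)/C(C)=C1\CC[C@@]2(O1)[C@H](C)CC[C@H](C(C)(C)O)[C@@]2(C)CCC(=O)O | intermediate
18 | 3-[(1'R,2'R,3'S,6'R)-3'-(2-hydroxypropan-2-yl)-6-(methoxycarbonyl)-2',5,6',8-tetramethyl-7-oxo-3,7-dihydrospiro[cyclohepta[b]furan-2,1'-cyclohexan]-2'-yl]propanoic acid (CNP0448476.2) | COC(=O)c1c(C)cc2c(c(C)c1=O)O[C@]1(C2)[C@H](C)CC[C@H](C(C)(C)O)[C@@]1(C)CCC(=O)O | target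

**Totals**
Total step count: 8. Longest linear sequence: 8 steps (1 → 5 → 6 → 7 → 8 → 11 → 15 → 17 → 18).

**Three steps most likely to fail, each with a fallback**

Step 8 (new seven-membered ring closure; a Nazarov-type closure of the cross-conjugated dienone or simple acetal hydrolysis could compete). The fallback sets out from 17. Pyridinium p-toluenesulfonate in wet acetone is used only to hydrolyse the acetal, giving the aldehyde 3-[(2E,5R,6R,7S,10R)-7-(2-hydroxypropan-2-yl)-2-[(4E)-4-(methoxycarbonyl)-5-methyl-3,6-dioxohex-4-en-2-ylidene]-6,10-dimethyl-1-oxaspiro[4.5]decan-6-yl]propanoic acid F4. The ring is then closed under basic instead of acidic activation (pyrrolidine/AcOH or DBU; vinylogous aldol condensation through the γ-deprotonated vinylogous ester, then dehydration to the tropone). It comes back to the route at 18.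

Step 7 (ketone Knoevenagel on a substrate carrying a free acid, a tertiary alcohol and an enol ether under TiCl4). The fallback sets out from 12 and moves the condensation to simple material. 13 is isolated after the methylation and condensed with 16 (TiCl4, pyridine) to methyl (2E)-2-(1,1-dimethoxypropan-2-ylidene)-3-oxopentanoate F2. The kinetic cross-conjugated lithium enolate of F2 (LiN(i-Pr)2, −78 °C, deprotonation at the propionyl CH2) then opens the dilithium salt of 11 to the hydroxy diketone 3-[(1R,2R,3S,6R)-1-[(6E)-8,8-dimethoxy-6-(methoxycarbonyl)-4,7-dimethyl-3,5-dioxooct-6-en-1-yl]-1-hydroxy-3-(2-hydroxypropan-2-yl)-2,6-dimethylcyclohexyl]propanoic acid F3, which pyridinium p-toluenesulfonate dehydrates to the enol ether. It comes back at 17.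

Step 1 (enantioselectivity with an alkenyl Grignard reagent, and direct Michael trapping of the magnesium enolate, which may oligomerise the acrylate). The fallback sets out from 1 and 2. The same copper-catalysed addition is run with Me3SiCl present, which also accelerates the addition, so that enolate 4 is captured and isolated as the silyl enol ether (R)-trimethyl{[2-methyl-3-(prop-1-en-2-yl)cyclohex-1-en-1-yl]oxy}silane F1. F1 is then joined to 3 in a separate Mukaiyama–Michael reaction (TiCl4, CH2Cl2, −78 °C, or catalytic tetrabutylammonium difluorotriphenylsilicate). It comes back at 5.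

**Further compounds**
F1 | step 1 | (R)-trimethyl{[2-methyl-3-(prop-1-en-2-yl)cyclohex-1-en-1-yl]oxy}silane | CC1=C(O[Si](C)(C)C)CCC[C@@H]1C(C)=C
F2 | step 7 | methyl (2E)-2-(1,1-dimethoxypropan-2-ylidene)-3-oxopentanoate | CCC(=O)/C(C(=O)OC)=C(/C)C(OC)OC
F3 | step 7 | 3-[(1R,2R,3S,6R)-1-[(6E)-8,8-dimethoxy-6-(methoxycarbonyl)-4,7-dimethyl-3,5-dioxooct-6-en-1-yl]-1-hydroxy-3-(2-hydroxypropan-2-yl)-2,6-dimethylcyclohexyl]propanoic acid | O[C@]1(CCC(=O)C(C)C(=O)/C(C(=O)OC)=C(/C)C(OC)OC)[C@H](C)CC[C@H](C(C)(C)O)[C@@]1(C)CCC(=O)O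
F4 | step 8 | 3-[(2E,5R,6R,7S,10R)-7-(2-hydroxypropan-2-yl)-2-[(4E)-4-(methoxycarbonyl)-5-methyl-3,6-dioxohex-4-en-2-ylidene]-6,10-dimethyl-1-oxaspiro[4.5]decan-6-yl]propanoic acid | COC(=O)/C(=C(\C)C=O)C(=O)/C(C)=C1\CC[C@@]2(O1)[C@H](C)CC[C@H](C(C)(C)O)[C@@]2(C)CCC(=O)O
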